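Per unit of concentration, E passes on to Z faster than J passes to E, by the selectivity factor s = 3.12.

    L + Q + E → Q + Z (k1 = 229 M⁻² s⁻¹, Ea1 = 35.0 kJ mol⁻¹)
    J + L + Q → Q + E (k2 = 73.3 M⁻² s⁻¹, Ea2 = 38.0 kJ mol⁻¹)
    (constants at 0 °C)

all flasks: Q 9.9 mol%; time 3.0 min

|  | J | L | temperature | remark |
|---|---|---|---|---|
| east | 0.010 M (fed, over 80 s) | 5.00 equiv | 0 °C | all else is in the flask from the start; the feed brings no volume worth counting |
| south | 0.010 M | 5.00 equiv (fed, over 80 s) |  | the addition at −20 °C, then warmed to 0 °C; the feed brings no volume worth counting |
| north-west | 0.010 M | 5.00 equiv (fed, over 20 s) | 0 °C | all else is in the flask from the start; the feed brings no volume worth counting |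
| west | 0.010 M | 5.00 equiv (fed, over 80 s) | 0 °C | all else is in the flask from the start; the feed brings no volume worth counting |
| north-east | 0.010 M (in portions, 2, over 80 s) | 5.00 equiv | 0 °C | first portion at the start, last at 80 s |

- the best flask by share of E in E plus Z; "all alike" if 1.5 percentage points covers them all (east / south / north-west / west / north-east / all alike)
- share of E in E plus Z at the end, east
- share of E in E plus Z at the end, south
- share of E in E plus Z at the end, north-west
- share of E in E plus Z at the end, west
- share of E in E plus Z at the end, north-east

- all constants are for 0 °C and move with temperature by the activation energies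

Ruth compares rates at one moment. Both steps carry c_L and c_Q, so the loss of E over the making of E is s times c_E/c_J. The recipe's L and Q drop out. The activation energies are close, 35.0 kJ mol⁻¹ and 38.0 kJ mol⁻¹. So she expects the flasks to come out alike.

Tom asks how that comparison drifts. As J is used, c_E/c_J climbs, so the share of E falls. L and Q have left the ratio, but both rates, and with them the speed of the drift, still carry c_L and c_Q.

I side with Tom and reckon his way. With c_L and c_Q as charged, J is pseudo-first-order, with a lifetime of 276 s. Define the clock τ as the time a J molecule spends under full c_L at 0 °C, divided by that lifetime. With y = exp(−τ), the share of E is (y − y^s)/((s − 1)(1 − y)).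

In north-west, L arrives on average 10.0 s late, so τ = 0.617 and the share is 40.3%.

In east, west and north-east, the average lateness is 40.0 s, whichever species is fed. So those flasks share τ = 0.508 and a share of 46.9%.

In south, the cold scales the speed of J's step by 0.267 during the feed. That leaves 111 s of full time, so τ = 0.402 and the share is 54.7%. The spread from south to north-west is 14 percentage points, against a margin of 1.5 points.

The forecast takes Tom's side with its own figures, not mine: south best at 56.3%, west at 49%, east at 48.4%, north-east at 48% and north-west at 43.4%, since “less exposure gives a higher share”.

The flask gives south as best, at 56.1%. West gives 49.0%, east 48.5%, north-east 47.7% and north-west 42.8%. So the flasks part as Tom expected, south standing above north-west by 13 points. Ruth keeps the flasks of equal clock: east, west and north-east lie within 1.3 points, inside the margin. J left at the end of north-west is 56.3%. Read back from that reading, north-west's clock is 0.574, a little behind my 0.617.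

Take north-west again with 1.20 equiv of L. The clock scales with c_L, so τ = 0.148 and the rule gives a share of 79.6%. That neighbour computes to 80.8%, with 87.1% of J left.

Its constants are invented; the run is a simulation.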